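The data were computed from invented constants; the scatter is artificial.

I started from the last readings of the two earlier runs, grey and green, and asked what they could say of autumn, noon and spring, three flasks that differ in Jo and are read at 2.5 min.

| flask | Rx | Jo | Ez | remark | time |
|---|---|---|---|---|---|
| grey | 1 M | 1.2 M | 99 mM | run made earlier |  |
| green | 1 M | 2.5 M | 99 mM | run made earlier |  |
| autumn | 1.0 M | 1.00 M | 99 mM |  | 2.5 min |
| noon | 1.0 M | 1.50 M | 99 mM |  | 2.5 min |
| spring | 1.0 M | 2.20 M | 99 mM |  | 2.5 min |

- grey (time / s: Rx / %, Eb / %): 10.0: 88.3, 7.4; 12.0: 85.7, 8.1; 20.0: 77.9, 13.3; 30.0: 69.7, 20.0; 50.0: 54.9, 30.4; 60.0: 49.9, 36.4; 120: 25.7, 58.1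
- green (time / s: Rx / %, Eb / %): 15.0: 68.3, 20.9; 30.0: 44.5, 40.4; 50.0: 24.9, 60.4; 60.0: 17.3, 67.4; 80.0: 9.0, 79.7; 90.0: 6.7, 84.1; 120: 2.3, 92.1

(each reading ± 0.5 percentage points)

1. part of the Rx that has reacted at the end, autumn
2. part of the Rx that has reacted at the end, noon
3. part of the Rx that has reacted at the end, spring
4. what raising the concentration of Jo from its lowest to its highest value here does to the part of the Rx that has reacted (changes below 5 percentage points count as none) (it rises / it falls / no change)

- what has gone from Rx into another species counts as reacted, even if it can come back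

At 120 s the grey run held 25.7 % of its Rx and the green run 2.3 %. I folded each flask into one number, a Damköhler number that I call the fold number n. It counts how many times e has divided Rx, and I expected it to grow with cJo times t:

n = ln(cRx at the start / cRx) = G · cJo · t

part reacted = 1 − exp(−n)

Grey gave n = 1.36 and green n = 3.77. At equal time, grey scaled by cJo promised green only 2.83, less than green showed. So one number was not enough: G, as read from these runs, rose with Jo. I therefore scaled each flask from a run close to it in Jo:

autumn, from grey: n = 1.42, reacted 75.7 %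

noon, from grey: n = 2.12, reacted 88.0 %

spring, from green: n = 4.15, reacted 98.4 %

I carried forward that last value, the fold number of spring, the logarithm of how far its Rx shrinks by the time of reading.

The forecast gave 76 %, 89 % and 98 %, its noon figure higher than mine. Of the part reacted as Jo goes up, its verdict was: it rises, in its words “Conversion therefore rises with Jo”.

The flasks gave 73.4 %, 90.2 % and 98.4 %. Of the part reacted as Jo went up from autumn to spring, the result was: it rises, by 25 percentage points.

    Ez → 2 Qo (k = 0.100 min⁻¹)
    Rx + Wa ⇌ Rx.Wa, settled at all times (K = 1.20 M⁻¹)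
    Rx + Ve → Wa + Uv (k = 20000 M⁻¹ s⁻¹)
    2 Uv → Qi (k = 1.20 × 10⁷ M⁻¹ s⁻¹)
    2 Ve → Dw (k = 6.00 × 10⁶ M⁻¹ s⁻¹)
    Rx + Qo → Gu + Uv (k = 5.80 × 10⁵ M⁻¹ min⁻¹)
    Jo + Uv ⇌ Eb + Ve (K = 0.930, k = 1.00 × 10⁵ M⁻¹ min⁻¹)

Spring's 1.6 % of unbound Rx is a fold number of 4.14, beside my 4.15. The neighbour was spring read at 1.5 min. Scaling with t, I reckoned n = 2.49 for it, so 91.7 % reacted. That neighbour gave 89.8 %, a fold number of 2.29. Of the charged Rx in that neighbour, Eb held 78.7 % and Rx.Wa 8.54 %.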